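**Retrosynthetic overview** (drimane numbering: ring A = C1–C5, C10; ring B = C5–C10; C11 = CH2O; C12 = exocyclic CH2)

- The aryl ether is made last by Mitsunobu coupling of isofraxidin with alcohol 15. C9–C11 and the C8=C12 methylene come from γ-selective indium allylation of formaldehyde by allylic bromide 14, which sets C9 anti to the C10 methyl.
- The C4 gem-dimethyl group comes from double methylation of the cross-conjugated enolate of enone 12, itself from enal 11.
- Ring B (C5–C6 and C8=C9) is closed in one pot by a [3+3] annulation: enantioselective copper-catalysed 1,4-addition of the acetal-bearing alkylzirconocene 8 (from alkene 7 and Cp2Zr(H)Cl) to prochiral dienone 6, then acetal hydrolysis and dialdehyde aldol condensation.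
- Ring A is formed first (dienone 6 from benzoic acid by Birch reductive methylation and bis-allylic oxidation), ring B second.
- Enabling feature: quaternary C10 lies between C1=C2 and C5 with the C3 carbonyl para to it, so ring A is a desymmetrised 4,4-disubstituted cyclohexa-2,5-dienone and C5 is an enone β-carbon. C9 on C10 is a formyl carbon without α-hydrogen, so it can only be the acceptor in the aldol closure of C8=C9.

Key step: step 7

Remark: the target is (5S,9S,10R), i.e. trans-fused with CH2OAr anti to the C10 methyl. The (S,R,R)-ligand is assumed, by analogy with other 4,4-disubstituted cyclohexadienones, to give the (4S,5R) adduct; if the sense of induction is opposite, the (R,S,S)-ligand is used. In the SMILES of zirconium compounds the η5-cyclopentadienyl ligands are written as σ-bonded C5H5 groups.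

**Step 1**
Reactants: 1 benzoic acid
Product: 2 1-methylcyclohexa-2,5-diene-1-carboxylic acid
Conditions: Li, NH3 (l), THF, −78 °C; MeI; then NH4Cl, aq. HCl
Reagents that add atoms: iodomethane, CI
Why: Birch reduction gives the 1,4-dihydro dianion, whose carboxylate-stabilised C1 carbanion is methylated in situ (Birch reductive alkylation); no stereocentre is formed.

**Step 2**
Reactants: 2 1-methylcyclohexa-2,5-diene-1-carboxylic acid
Product: 3 (1-methylcyclohexa-2,5-dien-1-yl)methanol
Conditions: LiAlH4, THF, 0 °C→reflux
Reagents that add atoms: none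
Why: hydride reduction of the acid to the primary alcohol leaves the unconjugated 1,4-diene untouched.

**Step 3**
Reactants: 3 (1-methylcyclohexa-2,5-dien-1-yl)methanol
Product: 4 1-methylcyclohexa-2,5-diene-1-carbaldehyde
Conditions: Dess–Martin periodinane, CH2Cl2, 0→23 °C
Reagents that add atoms: none
Why: Dess–Martin oxidation gives the non-enolisable aldehyde under mild conditions that should avoid double-bond migration or aromatisation.

**Step 4**
Reactants: 4 1-methylcyclohexa-2,5-diene-1-carbaldehyde
Product: 5 3-(dimethoxymethyl)-3-methylcyclohexa-1,4-diene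
Conditions: HC(OMe)3, MeOH, TsOH·H2O (cat.), 23 °C
Reagents that add atoms: trimethyl orthoformate, COC(OC)OC; methanol, CO
Why: acid-catalysed acetalisation with the orthoformate as water scavenger turns C9 into a branched group that is stable to organometallics.

**Step 5**
Reactants: 5 3-(dimethoxymethyl)-3-methylcyclohexa-1,4-diene
Product: 6 4-(dimethoxymethyl)-4-methylcyclohexa-2,5-dien-1-one
Conditions: pyridinium dichromate (C5H5NH)2Cr2O7, t-BuOOH, Celite, benzene, 10→23 °C
Reagents that add atoms: tert-butyl hydroperoxide, CC(C)(C)OO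
Why: chromium-mediated allylic oxidation of the doubly allylic CH2 of a 3,3-disubstituted cyclohexa-1,4-diene gives the cross-conjugated dienone, as is known for Birch-alkylation products.

**Step 6**
Reactants: 7 4,4-diethoxybut-1-ene
Product: 8 chlorido(4,4-diethoxybutyl)bis(cyclopentadienyl)zirconium
Conditions: Cp2Zr(H)Cl (1.0 equiv), CH2Cl2, 23 °C; the solution is used directly
Reagents that add atoms: chloridobis(cyclopentadienyl)hydridozirconium, Cl[ZrH](C1C=CC=C1)C1C=CC=C1
Why: hydrozirconation adds Zr–H across the terminal alkene with the metal at the unhindered terminal carbon, so each zirconium centre carries one transferable 4,4-diethoxybutyl group from one alkene, and the acetal is tolerated; no stereocentre is formed.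

**Step 7**
Reactants: 6 4-(dimethoxymethyl)-4-methylcyclohexa-2,5-dien-1-one; 8 chlorido(4,4-diethoxybutyl)bis(cyclopentadienyl)zirconium
Product: 11 (4aR,8aS)-8a-methyl-6-oxo-3,4,4a,5,6,8a-hexahydronaphthalene-2-carbaldehyde, via keto bis-acetal 9 (not isolated), via dialdehyde 10 (not isolated)
Conditions: (CuOTf)2·C6H6 (5 mol %), (S,R,R)-phosphoramidite [O,O′-(S)-1,1′-binaphthalene-2,2′-diyl N,N-bis((R)-1-phenylethyl)phosphoramidite] (10 mol %), 8 (1.5 equiv, CH2Cl2 solution), t-BuOMe, 23 °C; then AcOH–H2O–THF, 55 °C; then piperidine (0.5 equiv), 55 °C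
Reagents that add atoms: water, O
Why: Monovalent copper bound to the phosphoramidite transmetalates with alkylzirconocene 8 and transfers the 4,4-diethoxybutyl group to C5 of one enantiotopic enone arm of 6, giving a zirconium enolate that is protonated to 9 when the acid is added; aqueous acetic acid then unmasks both acetals, and piperidinium acetate converts the enolisable side-chain aldehyde of 10 into its enamine, which attacks the C9 formyl group and loses water to give the C8=C9 enal. The closest known reaction types are the copper–phosphoramidite 1,4-addition to cyclic enones of alkylzirconocenes made by hydrozirconation of alkenes, the copper–phosphoramidite desymmetrisation of 4,4-disubstituted cyclohexa-2,5-dienones with alkylzinc reagents, and the amine-salt cyclisation of 1,7-dialdehydes to cyclohexene carbaldehydes. Ring B is the only ring closed, by a 6-(enolexo)-exo-trig aldol condensation, after the C5–C6 bond has been made intermolecularly in the same flask. C10 is set by the catalyst's choice between the two enantiotopic enone arms, and C5 by delivery of the alkyl group anti to the branched dimethoxymethyl group, i.e. cis to the methyl, which is the relation that makes the ring fusion trans. The step needs arm and face selectivity in the addition and aldehyde-to-aldehyde chemoselectivity in the condensation; the first should come from a matched ligand plus the bulk of the acetal, the second from the fact that only the side-chain aldehyde forms an enamine under these mild conditions, that C9 has no α-hydrogen, and that dehydration to the conjugated enal is irreversible.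

**Step 8**
Reactants: 11 (4aR,8aS)-8a-methyl-6-oxo-3,4,4a,5,6,8a-hexahydronaphthalene-2-carbaldehyde
Product: 12 (4aS,8aR)-6-(hydroxymethyl)-4a-methyl-4a,7,8,8a-tetrahydronaphthalen-2(1H)-one
Conditions: NaBH4 (0.3 equiv), EtOH–CH2Cl2, −78 °C
Reagents that add atoms: none
Why: at low temperature borohydride reduces the conjugated aldehyde (1,2-reduction) much faster than the conjugated ketone, so the enone should survive.

**Step 9**
Reactants: 12 (4aS,8aR)-6-(hydroxymethyl)-4a-methyl-4a,7,8,8a-tetrahydronaphthalen-2(1H)-one
Product: 13 (4aS,8aS)-6-(hydroxymethyl)-1,1,4a-trimethyl-4a,7,8,8a-tetrahydronaphthalen-2(1H)-one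
Conditions: LiN(iPr)2 (2.2 equiv), THF, −78 °C; MeI; then LiN(iPr)2 (1.2 equiv), −78 °C; MeI, −78→−20 °C
Reagents that add atoms: iodomethane, CI
Why: C4 is the only enolisable position (C10 is quaternary, so no γ-deprotonation), so two kinetic deprotonation/alkylation cycles of the cross-conjugated lithium enolate should install the gem-dimethyl group while the alcohol is carried as its unreactive lithium alkoxide.

**Step 10**
Reactants: 13 (4aS,8aS)-6-(hydroxymethyl)-1,1,4a-trimethyl-4a,7,8,8a-tetrahydronaphthalen-2(1H)-one
Product: 14 (4aS,8aS)-6-(bromomethyl)-1,1,4a-trimethyl-4a,7,8,8a-tetrahydronaphthalen-2(1H)-one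
Conditions: CBr4, PPh3, CH2Cl2, 0 °C
Reagents that add atoms: carbon tetrabromide, BrC(Br)(Br)Br
Why: the Appel reaction converts the primary allylic alcohol into the bromide under neutral conditions compatible with the enone.

**Step 11**
Reactants: 14 (4aS,8aS)-6-(bromomethyl)-1,1,4a-trimethyl-4a,7,8,8a-tetrahydronaphthalen-2(1H)-one
Product: 15 (4aR,5S,8aS)-5-(hydroxymethyl)-1,1,4a-trimethyl-6-methylidene-4a,5,6,7,8,8a-hexahydronaphthalen-2(1H)-one
Conditions: In (powder), 37% aq. HCHO, THF–H2O, 23 °C
Reagents that add atoms: formaldehyde, C=O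
Why: in this Barbier-type indium allylation the allylindium reacts with formaldehyde at its γ-carbon (C9) through a six-membered transition state with transposition to the exocyclic C8=C12 alkene, and the C9–C11 bond should form on the face anti to the pseudo-axial C10 methyl, giving the (S)-configured C9.

**Step 12**
Reactants: 15 (4aR,5S,8aS)-5-(hydroxymethyl)-1,1,4a-trimethyl-6-methylidene-4a,5,6,7,8,8a-hexahydronaphthalen-2(1H)-one; 16 isofraxidin
Product: 17 7-{[(1S,4aS,8aR)-5,5,8a-trimethyl-2-methylidene-6-oxo-1,2,3,4,4a,5,6,8a-octahydronaphthalen-1-yl]methoxy}-6,8-dimethoxy-2H-chromen-2-one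
Conditions: PPh3, DIAD, THF, 0→23 °C
Reagents that add atoms: none
Why: Mitsunobu etherification couples the primary alcohol with the acidic 7-hydroxycoumarin at the CH2 carbon, so no stereocentre is touched.

**Compound list**

1 | benzoic acid | OC(=O)c1ccccc1 | starting material
2 | 1-methylcyclohexa-2,5-diene-1-carboxylic acid | CC1(C(=O)O)C=CCC=C1 | intermediate
3 | (1-methylcyclohexa-2,5-dien-1-yl)methanol | CC1(CO)C=CCC=C1 | intermediate
4 | 1-methylcyclohexa-2,5-diene-1-carbaldehyde | CC1(C=O)C=CCC=C1 | intermediate
5 | 3-(dimethoxymethyl)-3-methylcyclohexa-1,4-diene | COC(OC)C1(C)C=CCC=C1 | intermediate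
6 | 4-(dimethoxymethyl)-4-methylcyclohexa-2,5-dien-1-one | COC(OC)C1(C)C=CC(=O)C=C1 | intermediate
7 | 4,4-diethoxybut-1-ene | C=CCC(OCC)OCC | starting material
8 | chlorido(4,4-diethoxybutyl)bis(cyclopentadienyl)zirconium | CCOC(OCC)CCC[Zr](Cl)(C1C=CC=C1)C1C=CC=C1 | intermediate
9 | (4S,5R)-5-(4,4-diethoxybutyl)-4-(dimethoxymethyl)-4-methylcyclohex-2-en-1-one | CCOC(OCC)CCC[C@@H]1CC(=O)C=C[C@@]1(C)C(OC)OC | intermediate
10 | (1S,6R)-1-methyl-4-oxo-6-(4-oxobutyl)cyclohex-2-ene-1-carbaldehyde | O=CCCC[C@@H]1CC(=O)C=C[C@@]1(C)C=O | intermediate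
11 | (4aR,8aS)-8a-methyl-6-oxo-3,4,4a,5,6,8a-hexahydronaphthalene-2-carbaldehyde | O=CC=1CC[C@@H]2CC(=O)C=C[C@@]2(C)C=1 | intermediate
12 | (4aS,8aR)-6-(hydroxymethyl)-4a-methyl-4a,7,8,8a-tetrahydronaphthalen-2(1H)-one | OCC=1CC[C@@H]2CC(=O)C=C[C@@]2(C)C=1 | intermediate
13 | (4aS,8aS)-6-(hydroxymethyl)-1,1,4a-trimethyl-4a,7,8,8a-tetrahydronaphthalen-2(1H)-one | OCC=1CC[C@@H]2C(C)(C)C(=O)C=C[C@@]2(C)C=1 | intermediate
14 | (4aS,8aS)-6-(bromomethyl)-1,1,4a-trimethyl-4a,7,8,8a-tetrahydronaphthalen-2(1H)-one | BrCC=1CC[C@@H]2C(C)(C)C(=O)C=C[C@@]2(C)C=1 | intermediate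
15 | (4aR,5S,8aS)-5-(hydroxymethyl)-1,1,4a-trimethyl-6-methylidene-4a,5,6,7,8,8a-hexahydronaphthalen-2(1H)-one | C=C1CC[C@@H]2C(C)(C)C(=O)C=C[C@@]2(C)[C@H]1CO | intermediate
16 | isofraxidin (7-hydroxy-6,8-dimethoxy-2H-chromen-2-one) | COc1cc2ccc(=O)oc2c(OC)c1O | starting material
17 | 7-{[(1S,4aS,8aR)-5,5,8a-trimethyl-2-methylidene-6-oxo-1,2,3,4,4a,5,6,8a-octahydronaphthalen-1-yl]methoxy}-6,8-dimethoxy-2H-chromen-2-one | C=C1CC[C@@H]2C(C)(C)C(=O)C=C[C@@]2(C)[C@H]1COc1c(OC)cc2ccc(=O)oc2c1OC | target

**Step count and risks**

Total step count: 12. Longest linear sequence: 11 (steps 1–5 and 7–12; step 6 is a one-step branch).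

Steps most likely to fail:

1. Step 7. The alkyl group may add with incomplete preference for the face anti to the acetal. In the acid phase the ring-A ketone enol may also attack the side-chain aldehyde instead of the wanted aldehyde-to-aldehyde condensation. The fallback sets out from 6 and 8 and separates the two events. The 1,4-addition is quenched with aqueous NH4Cl and keto bis-acetal 9 is isolated, the minor cis adduct being removed by chromatography. Ketone 9 is then methylated twice (LiN(iPr)2, MeI) to (4R,5S)-5-(4,4-diethoxybutyl)-4-(dimethoxymethyl)-4,6,6-trimethylcyclohex-2-en-1-one F1, in which C4 is blocked so that only the dialdehyde condensation remains possible. Aqueous acetic acid and then piperidinium acetate should give (4aS,8aS)-5,5,8a-trimethyl-6-oxo-3,4,4a,5,6,8a-hexahydronaphthalene-2-carbaldehyde F2, and NaBH4 at −78 °C reduces it to 13, where the route is rejoined.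

2. Step 11. The allylindium may bond to formaldehyde through C12 instead of C9, or attack with poor facial selectivity, or be protonated before it reacts. The fallback sets out from 14 and replaces the allylmetal addition by an ene reaction. Radical reduction (Bu3SnH, AIBN, benzene, 80 °C) should give (4aS,8aS)-1,1,4a,6-tetramethyl-4a,7,8,8a-tetrahydronaphthalen-2(1H)-one F3. Its trisubstituted C8=C9 alkene is then treated with paraformaldehyde and Me2AlCl in CH2Cl2; formaldehyde should add at C9 anti to the C10 methyl with hydrogen transfer from the C12 methyl, giving 15, where the route is rejoined.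

3. Step 12. The phosphonium-activated alcohol is β-branched and axial, and the phenol is flanked by two methoxy groups, so substitution may be slow and elimination to the diene may take over. The fallback sets out from 15 and 16 and uses a pre-formed sulfonate. MsCl and Et3N in CH2Cl2 at 0 °C give [(1S,4aS,8aR)-5,5,8a-trimethyl-2-methylidene-6-oxo-1,2,3,4,4a,5,6,8a-octahydronaphthalen-1-yl]methyl methanesulfonate F4. This is displaced by the caesium phenoxide of 16 (Cs2CO3, DMF, 60 °C) to give 17.

**Further compounds**

F1 | step 7 | (4R,5S)-5-(4,4-diethoxybutyl)-4-(dimethoxymethyl)-4,6,6-trimethylcyclohex-2-en-1-one | CCOC(OCC)CCC[C@@H]1C(C)(C)C(=O)C=C[C@@]1(C)C(OC)OC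
F2 | step 7 | (4aS,8aS)-5,5,8a-trimethyl-6-oxo-3,4,4a,5,6,8a-hexahydronaphthalene-2-carbaldehyde | O=CC=1CC[C@@H]2C(C)(C)C(=O)C=C[C@@]2(C)C=1
F3 | step 11 | (4aS,8aS)-1,1,4a,6-tetramethyl-4a,7,8,8a-tetrahydronaphthalen-2(1H)-one | CC=1CC[C@@H]2C(C)(C)C(=O)C=C[C@@]2(C)C=1
F4 | step 12 | [(1S,4aS,8aR)-5,5,8a-trimethyl-2-methylidene-6-oxo-1,2,3,4,4a,5,6,8a-octahydronaphthalen-1-yl]methyl methanesulfonate | C=C1CC[C@@H]2C(C)(C)C(=O)C=C[C@@]2(C)[C@H]1COS(C)(=O)=O
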